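**Plan**
Retrosynthesis cuts the propionate C–O bond, then C12–C13 (B-alkyl Suzuki coupling), C9–C10 (ring B, intramolecular Heck), C6–C7 (Wittig), and C3–C4 together with C5–C10 (ring A, Diels–Alder).
Forward: the C7–C12 arm (steps 1–8) and ring A (steps 9–12) are made separately and joined at C6–C7 (step 13); ring A therefore exists first, ring B closes at C9 (step 18), and the C13–C16 unit (steps 19–21), the free acid and the propionate follow (steps 22–24).
Feature used: C10 is an sp2 carbon of ring A (C1=C10) bonded to the quaternary C9 of ring B, so an alkenylpalladium at C10, made from the C10 enol triflate with C1=C10 already in place, can add to a C9=C11 alkene held by the C5–C8 tether and form C9–C10.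
Stereochemistry: C4 and C5 come from an enantioselective Diels–Alder addition to an E dienophile (ester trans to formyl), C8 from methyl (R)-3-hydroxy-2-methylpropanoate, C9 from the Heck step under control of C5 and C8, and the C13=C14 E alkene from syn hydrozirconation and a stereoretentive coupling.

Key step: step 18

Remark: atoms carry the halimane numbering throughout (ring A C1–C5 and C10, ring B C5–C10, side chain C11–C16, acid on C4).
Assumption: the oxazaborolidinium catalyst of step 12 is taken to shield one face of the bound enal; the catalyst enantiomer that leads to adduct 17 is fixed in the first run and the route is written for it.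

Step 1
Reactants: 1 methyl (R)-3-hydroxy-2-methylpropanoate
Product: 2 methyl (R)-3-[(tert-butyldimethylsilyl)oxy]-2-methylpropanoate
Conditions: TBSCl, imidazole, CH2Cl2, 0 °C to rt
Reagents that add atoms: tert-butyldimethylsilyl chloride, CC(C)(C)[Si](C)(C)Cl
Why: Silyl ether formation protects the primary hydroxyl and leaves the ester and the future C8 centre untouched.

Step 2
Reactants: 2 methyl (R)-3-[(tert-butyldimethylsilyl)oxy]-2-methylpropanoate
Product: 3 (R)-3-[(tert-butyldimethylsilyl)oxy]-2-methylpropanal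
Conditions: i-Bu2AlH, CH2Cl2, −78 °C; aqueous work-up
Reagents that add atoms: none
Why: Partial ester reduction with i-Bu2AlH stops at the aluminium hemiacetal at low temperature and should give the α-branched aldehyde without loss of configuration.

Step 3
Reactants: 3 (R)-3-[(tert-butyldimethylsilyl)oxy]-2-methylpropanal
Product: 4 tert-butyldimethyl{[(2S)-2-methylbut-3-yn-1-yl]oxy}silane
Conditions: dimethyl (1-diazo-2-oxopropyl)phosphonate, K2CO3, MeOH, 0 °C to rt
Reagents that add atoms: dimethyl (1-diazo-2-oxopropyl)phosphonate, COP(=O)(OC)C(=[N+]=[N-])C(C)=O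
Why: Seyferth–Gilbert homologation in the Ohira–Bestmann form turns the aldehyde into the terminal alkyne under mild carbonate conditions that spare the adjacent stereocentre.

Step 4
Reactants: 4 tert-butyldimethyl{[(2S)-2-methylbut-3-yn-1-yl]oxy}silane
Product: 6 tert-butyl{[(2S,3E)-4-iodo-2,3-dimethylbut-3-en-1-yl]oxy}dimethylsilane, via alkenyldimethylalane 5 (not isolated)
Conditions: AlMe3, Cp2ZrCl2 (20 mol%), CH2Cl2, 0 °C to rt; then I2, THF, −30 °C
Reagents that add atoms: trimethylaluminium, C[Al](C)C; iodine, II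
Why: Negishi zirconium-catalysed methylalumination adds methyl and aluminium syn with methyl on the internal carbon, and iodinolysis with retention should give the E iodide.

Step 5
Reactants: 6 tert-butyl{[(2S,3E)-4-iodo-2,3-dimethylbut-3-en-1-yl]oxy}dimethylsilane
Product: 7 tert-butyl{[(2S,3E)-2,3-dimethylpent-3-en-1-yl]oxy}dimethylsilane
Conditions: Me2Zn, Pd(PPh3)4 (5 mol%), THF, 0 °C to rt
Reagents that add atoms: dimethylzinc, C[Zn]C
Why: Negishi cross-coupling replaces iodine by methyl (C12) with retention of the E geometry.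

Step 6
Reactants: 7 tert-butyl{[(2S,3E)-2,3-dimethylpent-3-en-1-yl]oxy}dimethylsilane
Product: 8 (2S,3E)-2,3-dimethylpent-3-en-1-ol
Conditions: Bu4NF, THF, 0 °C to rt
Reagents that add atoms: none
Why: Fluoride-mediated desilylation frees the primary alcohol.

Step 7
Reactants: 8 (2S,3E)-2,3-dimethylpent-3-en-1-ol
Product: 9 (2S,3E)-1-iodo-2,3-dimethylpent-3-ene
Conditions: I2, PPh3, imidazole, CH2Cl2, 0 °C
Reagents that add atoms: iodine, II
Why: Appel-type iodination (Garegg–Samuelsson conditions) converts the primary alcohol by SN2 at C7 and does not touch the allylic centre.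

Step 8
Reactants: 9 (2S,3E)-1-iodo-2,3-dimethylpent-3-ene
Product: 10 [(2S,3E)-2,3-dimethylpent-3-en-1-yl]triphenylphosphonium iodide
Conditions: PPh3, MeCN, reflux
Reagents that add atoms: triphenylphosphine, c1ccc(cc1)P(c1ccccc1)c1ccccc1
Why: SN2 quaternisation of the phosphine by the primary iodide gives the Wittig salt.

Step 9
Reactants: 11 2,2-dimethoxyacetaldehyde; 12 methyl 2-(triphenylphosphoranylidene)propanoate
Product: 13 methyl (2E)-4,4-dimethoxy-2-methylbut-2-enoate
Conditions: CH2Cl2, rt
Reagents that add atoms: none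
Why: Wittig olefination with a stabilised ylide should give the E enoate, with the acetal carbon trans to the ester.

Step 10
Reactants: 13 methyl (2E)-4,4-dimethoxy-2-methylbut-2-enoate
Product: 14 methyl (2E)-2-methyl-4-oxobut-2-enoate
Conditions: aq HCl (1 M), acetone, rt
Reagents that add atoms: water, O
Why: Acid-catalysed acetal hydrolysis releases the aldehyde, and the E geometry (ester trans to formyl) is the stable one.

Step 11
Reactants: 15 (E)-but-2-enal
Product: 16 (1E)-1-[(triisopropylsilyl)oxy]buta-1,3-diene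
Conditions: i-Pr3SiOTf, Et3N, Et2O, 0 °C to rt
Reagents that add atoms: triisopropylsilyl trifluoromethanesulfonate, CC(C)[Si](OS(=O)(=O)C(F)(F)F)(C(C)C)C(C)C
Why: O-Silylation of the dienolate formed by γ-deprotonation of the enal gives the 1-silyloxydiene, expected mainly as the E isomer, the only one able to react in step 12.

Step 12
Reactants: 14 methyl (2E)-2-methyl-4-oxobut-2-enoate; 16 (1E)-1-[(triisopropylsilyl)oxy]buta-1,3-diene
Product: 17 methyl (1S,2R,3S)-2-formyl-1-methyl-3-[(triisopropylsilyl)oxy]cyclohex-4-ene-1-carboxylate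
Conditions: 3,3-diphenyl-1-(2-methylphenyl)tetrahydro-1H,3H-pyrrolo[1,2-c][1,3,2]oxazaborole (20 mol%, the antipode that furnishes the 1S,2R,3S adduct), HNTf2 (18 mol%), CH2Cl2, −78 °C
Reagents that add atoms: none
Why: In this catalytic enantioselective Diels–Alder reaction the formyl group bound to the chiral oxazaborolidinium ion sends the unsubstituted diene terminus to C4 and the oxygenated terminus to C5, suprafacial addition to the E dienophile fixes the C4 ester trans to the C5 formyl group, the catalyst face sets the absolute configuration of both centres, and the endo-placed silyloxy group at C10 is a centre erased in step 16.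

Step 13
Reactants: 10 [(2S,3E)-2,3-dimethylpent-3-en-1-yl]triphenylphosphonium iodide; 17 methyl (1S,2R,3S)-2-formyl-1-methyl-3-[(triisopropylsilyl)oxy]cyclohex-4-ene-1-carboxylate
Product: 19 methyl (1S,2R,3S)-2-[(1Z,3R,4E)-3,4-dimethylhexa-1,4-dien-1-yl]-1-methyl-3-[(triisopropylsilyl)oxy]cyclohex-4-ene-1-carboxylate, via phosphorus ylide 18 (not isolated)
Conditions: NaN(SiMe3)2, THF, 0 °C; then 17, −78 °C to rt
Reagents that add atoms: none
Why: Wittig olefination with the non-stabilised ylide joins C6 to C7 as the Z alkene at low temperature, where the hindered aldehyde should keep its C5 configuration.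

Step 14
Reactants: 19 methyl (1S,2R,3S)-2-[(1Z,3R,4E)-3,4-dimethylhexa-1,4-dien-1-yl]-1-methyl-3-[(triisopropylsilyl)oxy]cyclohex-4-ene-1-carboxylate
Product: 20 methyl (1S,2R,3S)-2-[(3R,4E)-3,4-dimethylhex-4-en-1-yl]-1-methyl-3-[(triisopropylsilyl)oxy]cyclohexane-1-carboxylate
Conditions: H2 (3 atm), RhCl(PPh3)3 (10 mol%), toluene, rt
Reagents that add atoms: none
Why: Homogeneous hydrogenation with RhCl(PPh3)3 should saturate the two cis-disubstituted alkenes (C1=C2 and C6=C7) well before the trisubstituted C9=C11 alkene, and no stereocentre is formed.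

Step 15
Reactants: 20 methyl (1S,2R,3S)-2-[(3R,4E)-3,4-dimethylhex-4-en-1-yl]-1-methyl-3-[(triisopropylsilyl)oxy]cyclohexane-1-carboxylate
Product: 21 methyl (1S,2R,3S)-2-[(3R,4E)-3,4-dimethylhex-4-en-1-yl]-3-hydroxy-1-methylcyclohexane-1-carboxylate
Conditions: HF·pyridine, pyridine, THF, 0 °C to rt
Reagents that add atoms: none
Why: Acidic fluoride desilylation removes the silyl ether without base, so neither lactonisation onto the ester nor change at C5 is expected.

Step 16
Reactants: 21 methyl (1S,2R,3S)-2-[(3R,4E)-3,4-dimethylhex-4-en-1-yl]-3-hydroxy-1-methylcyclohexane-1-carboxylate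
Product: 22 methyl (1S,2R)-2-[(3R,4E)-3,4-dimethylhex-4-en-1-yl]-1-methyl-3-oxocyclohexane-1-carboxylate
Conditions: Dess–Martin periodinane, pyridine, CH2Cl2, 0 °C to rt
Reagents that add atoms: none
Why: Dess–Martin oxidation gives the C10 ketone under near-neutral conditions that should not epimerise the adjacent C5 centre.

Step 17
Reactants: 22 methyl (1S,2R)-2-[(3R,4E)-3,4-dimethylhex-4-en-1-yl]-1-methyl-3-oxocyclohexane-1-carboxylate
Product: 24 methyl (1S,2R)-2-[(3R,4E)-3,4-dimethylhex-4-en-1-yl]-1-methyl-3-{[(trifluoromethyl)sulfonyl]oxy}cyclohex-3-ene-1-carboxylate, via potassium enolate 23 (not isolated)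
Conditions: KN(SiMe3)2, THF, −78 °C; then PhNTf2, −78 °C to 0 °C
Reagents that add atoms: N-phenylbis(trifluoromethanesulfonimide), O=S(=O)(N(c1ccccc1)S(=O)(=O)C(F)(F)F)C(F)(F)F
Why: Kinetic enolisation takes an unhindered C1 hydrogen rather than the tertiary C5 hydrogen next to the quaternary C4, and O-triflation of the enolate fixes the C1=C10 enol triflate.

Step 18
Reactants: 24 methyl (1S,2R)-2-[(3R,4E)-3,4-dimethylhex-4-en-1-yl]-1-methyl-3-{[(trifluoromethyl)sulfonyl]oxy}cyclohex-3-ene-1-carboxylate
Product: 25 methyl (1S,5S,6R,8aS)-5-ethenyl-1,5,6-trimethyl-1,2,3,5,6,7,8,8a-octahydronaphthalene-1-carboxylate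
Conditions: Pd(OAc)2 (10 mol%), rac-BINAP (12 mol%), K2CO3, toluene, 80 °C
Reagents that add atoms: none
Why: The C10 enol triflate adds oxidatively to zerovalent palladium formed from Pd(OAc)2 and BINAP, the cationic alkenylpalladium inserts syn into the trisubstituted C9=C11 alkene, and β-hydride elimination of a C12 hydrogen leaves the vinyl group. The closest known reaction type is the intramolecular Heck cyclisation of alkenyl triflates onto trisubstituted alkenes that builds all-carbon quaternary centres. Ring B closes 6-exo-trig through the new C9–C10 bond. The C9 centre is set by the substrate: the tether leaves ring A at C5 on one face, so C9 must reach C10 on that face with C8 on the C5 side of the plane through Pd, C10, C9 and C11, which puts the C9 methyl over C1 and C11 next to palladium, and in this arrangement the C8 methyl sits pseudoequatorial, away from the metal. The step needs exo rather than endo insertion and one direction of elimination; the six-membered transition state secures the first, and because C9 becomes quaternary only the C12 hydrogens can be lost, so the new alkene cannot move. Racemic BINAP serves only as a wide-bite-angle bisphosphine for the cationic pathway, since the two existing centres act in the same sense.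

Step 19
Reactants: 26 but-2-yn-1-ol
Product: 27 tert-butyl(but-2-yn-1-yloxy)dimethylsilane
Conditions: TBSCl, imidazole, CH2Cl2, 0 °C to rt
Reagents that add atoms: tert-butyldimethylsilyl chloride, CC(C)(C)[Si](C)(C)Cl
Why: Silyl ether formation masks the hydroxyl before hydrozirconation.

Step 20
Reactants: 27 tert-butyl(but-2-yn-1-yloxy)dimethylsilane
Product: 29 tert-butyl{[(2E)-3-iodobut-2-en-1-yl]oxy}dimethylsilane, via alkenylzirconocene chloride 28 (not isolated)
Conditions: Cp2Zr(H)Cl, THF, rt to 40 °C; then I2, 0 °C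
Reagents that add atoms: iodine, II
Why: Schwartz hydrozirconation adds syn and, after equilibration, places zirconium on the methyl-bearing carbon, and iodinolysis with retention should give the E iodide.

Step 21
Reactants: 29 tert-butyl{[(2E)-3-iodobut-2-en-1-yl]oxy}dimethylsilane
Product: 30 (2E)-3-iodobut-2-en-1-ol
Conditions: Bu4NF, THF, 0 °C
Reagents that add atoms: none
Why: Fluoride-mediated desilylation frees the allylic alcohol without touching the alkenyl iodide.

Step 22
Reactants: 25 methyl (1S,5S,6R,8aS)-5-ethenyl-1,5,6-trimethyl-1,2,3,5,6,7,8,8a-octahydronaphthalene-1-carboxylate; 30 (2E)-3-iodobut-2-en-1-ol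
Product: 32 methyl (1S,5S,6R,8aS)-5-[(3E)-5-hydroxy-3-methylpent-3-en-1-yl]-1,5,6-trimethyl-1,2,3,5,6,7,8,8a-octahydronaphthalene-1-carboxylate, via B-alkyl-9-borabicyclononane 31 (not isolated)
Conditions: 9-BBN-H, THF, 60 °C; then 30, PdCl2(dppf) (5 mol%), aq NaOH (3 M), THF, 60 °C
Reagents that add atoms: none
Why: Anti-Markovnikov hydroboration touches only the monosubstituted vinyl group, and B-alkyl Suzuki–Miyaura coupling forms C12–C13 with retention, which fixes the E geometry at C13=C14.

Step 23
Reactants: 32 methyl (1S,5S,6R,8aS)-5-[(3E)-5-hydroxy-3-methylpent-3-en-1-yl]-1,5,6-trimethyl-1,2,3,5,6,7,8,8a-octahydronaphthalene-1-carboxylate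
Product: 33 (1S,5S,6R,8aS)-5-[(3E)-5-hydroxy-3-methylpent-3-en-1-yl]-1,5,6-trimethyl-1,2,3,5,6,7,8,8a-octahydronaphthalene-1-carboxylic acid
Conditions: KOH, MeOH/H2O, 80 °C; then aq HCl to pH 3
Reagents that add atoms: potassium hydroxide, [K+].[OH-]
Why: Saponification of the methyl ester on the quaternary C4 needs heat, which the allylic alcohol and both alkenes should tolerate.

Step 24
Reactants: 33 (1S,5S,6R,8aS)-5-[(3E)-5-hydroxy-3-methylpent-3-en-1-yl]-1,5,6-trimethyl-1,2,3,5,6,7,8,8a-octahydronaphthalene-1-carboxylic acid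
Product: 35 (1S,5S,6R,8aS)-1,5,6-trimethyl-5-[(3E)-3-methyl-5-(propanoyloxy)pent-3-en-1-yl]-1,2,3,5,6,7,8,8a-octahydronaphthalene-1-carboxylic acid, via mixed anhydride 34 (not isolated)
Conditions: (EtCO)2O, pyridine, DMAP (cat.), CH2Cl2, 0 °C to rt; then H2O, THF, rt
Reagents that add atoms: propanoic anhydride, CCC(=O)OC(=O)CC
Why: Pyridine/DMAP-promoted acylation esterifies the primary allylic alcohol, and the mixed anhydride formed at the hindered C4 acid is cleaved by water at its unhindered propanoyl carbonyl, which returns the free acid.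

**Compound list**
1 | methyl (R)-3-hydroxy-2-methylpropanoate | COC(=O)[C@H](C)CO | starting material
2 | methyl (R)-3-[(tert-butyldimethylsilyl)oxy]-2-methylpropanoate | COC(=O)[C@H](C)CO[Si](C)(C)C(C)(C)C | intermediate
3 | (R)-3-[(tert-butyldimethylsilyl)oxy]-2-methylpropanal | O=C[C@H](C)CO[Si](C)(C)C(C)(C)C | intermediate
4 | tert-butyldimethyl{[(2S)-2-methylbut-3-yn-1-yl]oxy}silane | C#C[C@H](C)CO[Si](C)(C)C(C)(C)C | intermediate
5 | {(1E,3S)-4-[(tert-butyldimethylsilyl)oxy]-2,3-dimethylbut-1-en-1-yl}dimethylalumane | C[Al](C)/C=C(\C)[C@H](C)CO[Si](C)(C)C(C)(C)C | intermediate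
6 | tert-butyl{[(2S,3E)-4-iodo-2,3-dimethylbut-3-en-1-yl]oxy}dimethylsilane | I/C=C(\C)[C@H](C)CO[Si](C)(C)C(C)(C)C | intermediate
7 | tert-butyl{[(2S,3E)-2,3-dimethylpent-3-en-1-yl]oxy}dimethylsilane | C/C=C(\C)[C@H](C)CO[Si](C)(C)C(C)(C)C | intermediate
8 | (2S,3E)-2,3-dimethylpent-3-en-1-ol | C/C=C(\C)[C@H](C)CO | intermediate
9 | (2S,3E)-1-iodo-2,3-dimethylpent-3-ene | C/C=C(\C)[C@H](C)CI | intermediate
10 | [(2S,3E)-2,3-dimethylpent-3-en-1-yl]triphenylphosphonium iodide | C/C=C(\C)[C@H](C)C[P+](c1ccccc1)(c1ccccc1)c1ccccc1.[I-] | intermediate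
11 | 2,2-dimethoxyacetaldehyde | COC(OC)C=O | starting material
12 | methyl 2-(triphenylphosphoranylidene)propanoate | COC(=O)C(C)=P(c1ccccc1)(c1ccccc1)c1ccccc1 | starting material
13 | methyl (2E)-4,4-dimethoxy-2-methylbut-2-enoate | COC(=O)/C(C)=C/C(OC)OC | intermediate
14 | methyl (2E)-2-methyl-4-oxobut-2-enoate | COC(=O)/C(C)=C/C=O | intermediate
15 | (E)-but-2-enal | C/C=C/C=O | starting material
16 | (1E)-1-[(triisopropylsilyl)oxy]buta-1,3-diene | C=C/C=C/O[Si](C(C)C)(C(C)C)C(C)C | intermediate
17 | methyl (1S,2R,3S)-2-formyl-1-methyl-3-[(triisopropylsilyl)oxy]cyclohex-4-ene-1-carboxylate (formyl trans to ester, cis to silyloxy) | O=C[C@H]1[C@@H](O[Si](C(C)C)(C(C)C)C(C)C)C=CC[C@]1(C)C(=O)OC | intermediate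
18 | [(2S,3E)-2,3-dimethylpent-3-en-1-ylidene]triphenylphosphorane | C/C=C(\C)[C@H](C)C=P(c1ccccc1)(c1ccccc1)c1ccccc1 | intermediate
19 | methyl (1S,2R,3S)-2-[(1Z,3R,4E)-3,4-dimethylhexa-1,4-dien-1-yl]-1-methyl-3-[(triisopropylsilyl)oxy]cyclohex-4-ene-1-carboxylate | C/C=C(\C)[C@H](C)/C=C\[C@H]1[C@@H](O[Si](C(C)C)(C(C)C)C(C)C)C=CC[C@]1(C)C(=O)OC | intermediate
20 | methyl (1S,2R,3S)-2-[(3R,4E)-3,4-dimethylhex-4-en-1-yl]-1-methyl-3-[(triisopropylsilyl)oxy]cyclohexane-1-carboxylate | C/C=C(\C)[C@H](C)CC[C@H]1[C@@H](O[Si](C(C)C)(C(C)C)C(C)C)CCC[C@]1(C)C(=O)OC | intermediate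
21 | methyl (1S,2R,3S)-2-[(3R,4E)-3,4-dimethylhex-4-en-1-yl]-3-hydroxy-1-methylcyclohexane-1-carboxylate | C/C=C(\C)[C@H](C)CC[C@H]1[C@@H](O)CCC[C@]1(C)C(=O)OC | intermediate
22 | methyl (1S,2R)-2-[(3R,4E)-3,4-dimethylhex-4-en-1-yl]-1-methyl-3-oxocyclohexane-1-carboxylate | C/C=C(\C)[C@H](C)CC[C@H]1C(=O)CCC[C@]1(C)C(=O)OC | intermediate
23 | potassium enolate of 22 toward C1 | C/C=C(\C)[C@H](C)CC[C@H]1C([O-])=CCC[C@]1(C)C(=O)OC.[K+] | intermediate
24 | methyl (1S,2R)-2-[(3R,4E)-3,4-dimethylhex-4-en-1-yl]-1-methyl-3-{[(trifluoromethyl)sulfonyl]oxy}cyclohex-3-ene-1-carboxylate | C/C=C(\C)[C@H](C)CC[C@H]1C(OS(=O)(=O)C(F)(F)F)=CCC[C@]1(C)C(=O)OC | intermediate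
25 | methyl (1S,5S,6R,8aS)-5-ethenyl-1,5,6-trimethyl-1,2,3,5,6,7,8,8a-octahydronaphthalene-1-carboxylate | C=C[C@]1(C)C2=CCC[C@](C)(C(=O)OC)[C@H]2CC[C@H]1C | intermediate
26 | but-2-yn-1-ol | CC#CCO | starting material
27 | tert-butyl(but-2-yn-1-yloxy)dimethylsilane | CC#CCO[Si](C)(C)C(C)(C)C | intermediate
28 | {(2E)-4-[(tert-butyldimethylsilyl)oxy]but-2-en-2-yl}chlorobis(cyclopentadienyl)zirconium (rings drawn σ-bonded) | C/C(=C\CO[Si](C)(C)C(C)(C)C)[Zr](Cl)(C1C=CC=C1)C1C=CC=C1 | intermediate
29 | tert-butyl{[(2E)-3-iodobut-2-en-1-yl]oxy}dimethylsilane | CC(C)(C)[Si](C)(C)OC/C=C(\C)I | intermediate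
30 | (2E)-3-iodobut-2-en-1-ol | OC/C=C(\C)I | intermediate
31 | 9-borabicyclo[3.3.1]nonan-9-yl adduct at C12 of 25 | C1CCC2CCCC1B2CC[C@]3(C)C4=CCC[C@](C)(C(=O)OC)[C@H]4CC[C@H]3C | intermediate
32 | methyl (1S,5S,6R,8aS)-5-[(3E)-5-hydroxy-3-methylpent-3-en-1-yl]-1,5,6-trimethyl-1,2,3,5,6,7,8,8a-octahydronaphthalene-1-carboxylate | OC/C=C(\C)CC[C@]1(C)C2=CCC[C@](C)(C(=O)OC)[C@H]2CC[C@H]1C | intermediate
33 | (1S,5S,6R,8aS)-5-[(3E)-5-hydroxy-3-methylpent-3-en-1-yl]-1,5,6-trimethyl-1,2,3,5,6,7,8,8a-octahydronaphthalene-1-carboxylic acid | OC/C=C(\C)CC[C@]1(C)C2=CCC[C@](C)(C(=O)O)[C@H]2CC[C@H]1C | intermediate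
34 | mixed propanoic anhydride of 35 at the C4 carboxyl | CCC(=O)OC/C=C(\C)CC[C@]1(C)C2=CCC[C@](C)(C(=O)OC(=O)CC)[C@H]2CC[C@H]1C | intermediate
35 | (1S,5S,6R,8aS)-1,5,6-trimethyl-5-[(3E)-3-methyl-5-(propanoyloxy)pent-3-en-1-yl]-1,2,3,5,6,7,8,8a-octahydronaphthalene-1-carboxylic acid (CNP0223570.1) | CCC(=O)OC/C=C(\C)CC[C@]1(C)C2=CCC[C@](C)(C(=O)O)[C@H]2CC[C@H]1C | target

**Totals and risks**
Total step count: 24. Longest linear sequence: 17 steps (1–8, 13–18, 22–24).

Step 12 (Diels–Alder). What may go wrong: weak facial discrimination at the trisubstituted dienophile, or diversion of the silyloxydiene into a vinylogous Mukaiyama-type addition at the activated formyl group instead of cycloaddition. The fallback sets out from iodide 9 and returns at ketone 22, so that ring A comes from conjugate-addition chemistry and steps 9–16 fall away. Commercial methyl 3-oxocyclohex-1-ene-1-carboxylate would take up Me2Zn under Cu(OTf)2 and a chiral N-heterocyclic carbene ligand (copper-catalysed asymmetric conjugate addition) to give the methylzinc enolate F1, which is silylated in the same flask with Me3SiOTf to the silyl enol ether F2. Dimethylmethyleneiminium iodide converts F2 into the Mannich base F3; N-methylation with MeI gives the ammonium iodide F4, and DBU eliminates it to the α-methylene ketone F5. The Grignard reagent F6, made from 9 and Mg, adds to F5 under CuBr·SMe2 catalysis, and protonation of the magnesium enolate F7 at −78 °C gives 22. C5 is then set only by that protonation, so the C5 epimer would have to be separated and recycled by base equilibration.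

Step 18 (Heck). What may go wrong: slow insertion at the hindered trisubstituted alkene, which lets reduction of the alkenylpalladium or loss of the triflate compete, or erosion of face selectivity at C9. The fallback sets out from ketone 22 and returns at ester 25. Ozonolysis of the only alkene of 22 (O3, then Me2S) gives the diketone F8. Wittig olefination of its less hindered methyl ketone with Ph3P=CHCH2SiMe3 gives the allylsilane F9. TiCl4 then promotes an intramolecular Hosomi–Sakurai allylation in which C9, the γ-carbon of the allylsilane, attacks the C10 ketone, forming C9–C10 and the vinyl group in the tertiary alcohol F10. Dehydration with Burgess reagent toward the less hindered C1 hydrogen gives 25.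

Step 14 (selective hydrogenation). What may go wrong: over-reduction of the trisubstituted C9=C11 alkene, or incomplete reduction of the hindered Z C6=C7 alkene. The fallback sets out from diene 19 and returns at alcohol 21. HF·pyridine removes the silyl group first to give the dienol F11. Hydrogenation with [Rh(nbd)(dppb)]BF4 is then directed by the free C10 hydroxyl to the allylic C1=C2 and homoallylic C6=C7 alkenes, while the remote C9=C11 alkene has no directing group, and 21 results.

**Further compounds**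
F1 | step 12 | methylzinc enolate of methyl (1S)-1-methyl-3-oxocyclohexane-1-carboxylate | C[Zn]OC1=C[C@@](C)(C(=O)OC)CCC1
F2 | step 12 | methyl (1S)-1-methyl-3-[(trimethylsilyl)oxy]cyclohex-2-ene-1-carboxylate | C[Si](C)(C)OC1=C[C@@](C)(C(=O)OC)CCC1
F3 | step 12 | methyl (1S)-2-[(dimethylamino)methyl]-1-methyl-3-oxocyclohexane-1-carboxylate (C2 epimers) | CN(C)CC1C(=O)CCC[C@]1(C)C(=O)OC
F4 | step 12 | N-methylammonium iodide of F3 | C[N+](C)(C)CC1C(=O)CCC[C@]1(C)C(=O)OC.[I-]
F5 | step 12 | methyl (1S)-1-methyl-2-methylidene-3-oxocyclohexane-1-carboxylate | C=C1C(=O)CCC[C@]1(C)C(=O)OC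
F6 | step 12 | [(2S,3E)-2,3-dimethylpent-3-en-1-yl]magnesium iodide | C/C=C(\C)[C@H](C)C[Mg]I
F7 | step 12 | iodomagnesium enolate of 22 toward C5 | C/C=C(\C)[C@H](C)CCC1=C(O[Mg]I)CCC[C@]1(C)C(=O)OC
F8 | step 18 | methyl (1S,2R)-1-methyl-2-[(3R)-3-methyl-4-oxopentyl]-3-oxocyclohexane-1-carboxylate | CC(=O)[C@H](C)CC[C@H]1C(=O)CCC[C@]1(C)C(=O)OC
F9 | step 18 | methyl (1S,2R)-2-[(3R)-3,4-dimethyl-6-(trimethylsilyl)hex-4-en-1-yl]-1-methyl-3-oxocyclohexane-1-carboxylate (alkene geometry open) | C[Si](C)(C)CC=C(C)[C@H](C)CC[C@H]1C(=O)CCC[C@]1(C)C(=O)OC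
F10 | step 18 | C10 tertiary alcohol corresponding to 25 (4a-hydroxy, saturated ring A, C10 configuration open) | C=C[C@]1(C)C2(O)CCC[C@](C)(C(=O)OC)[C@H]2CC[C@H]1C
F11 | step 14 | methyl (1S,2R,3S)-2-[(1Z,3R,4E)-3,4-dimethylhexa-1,4-dien-1-yl]-3-hydroxy-1-methylcyclohex-4-ene-1-carboxylate | C/C=C(\C)[C@H](C)/C=C\[C@H]1[C@@H](O)C=CC[C@]1(C)C(=O)OC
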